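**Assumption:** the target SMILES has no stereocentre and no stereogenic double bond. Cathafuran C is therefore achiral, and "single enantiomer" calls for no stereocontrol.

## Retrosynthetic overview
- The pyran ring is formed last, by oxidative cyclisation of one of two equivalent o-prenylphenol units in a C2-symmetric 2-arylbenzofuran triol.
- The furan ring comes from the key step. C3–C3a forms by SRN1 coupling of a resorcinol-derived aryl radical with the enolate of a 2,6-diprenylaryl methyl ketone, and O1–C2 then forms by cyclodehydration in the same pot.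
- In the ketone, the prenyl groups come from a 2,6-dibromide (Br/Li exchange, prenyl bromide). The acetyl group is set meta to both oxygens by Ir C–H borylation and acylative Suzuki coupling.
- Both arenes come from resorcinol, C2/C3 from acetic anhydride, and both C5 units from prenyl bromide. Ring order: furan, then pyran.

## Route

**Step 1**
Reactants: 1 resorcinol
Product: 2 1,3-bis(methoxymethoxy)benzene
Conditions: NaH (2.2 equiv), MOMCl (2.2 equiv), DMF, 0 °C → rt
Reagents that add atoms: chloromethyl methyl ether (MOMCl), COCCl
Why: Williamson-type MOM protection of both phenoxides gives acetals that survive Ir/Pd catalysis, organolithiums and radical-anion conditions and are removed in the single acidic operation of step 6; no stereocentre is formed.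

**Step 2**
Reactants: 2 1,3-bis(methoxymethoxy)benzene
Product: 3 1-iodo-2,4-bis(methoxymethoxy)benzene
Conditions: NIS (1.05 equiv), MeCN, rt, dark
Reagents that add atoms: N-iodosuccinimide, O=C1CCC(=O)N1I
Why: Electrophilic aromatic iodination goes to C4 (para to one acetal oxygen, ortho to the other) because the site between the two acetals is shielded, and this gives the aryl-radical precursor.

**Step 3**
Reactants: 2 1,3-bis(methoxymethoxy)benzene; 4 acetic anhydride
Product: 6 1-[3,5-bis(methoxymethoxy)phenyl]ethanone, via aryl pinacol boronate 5 (not isolated)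
Conditions: [Ir(OMe)(cod)]2 (1.5 mol %), dtbpy (3 mol %), B2pin2 (0.55 equiv), THF, 80 °C; then 4 (1.5 equiv), Pd(OAc)2 (3 mol %), P(4-MeOC6H4)3 (7 mol %), H2O (2.5 equiv), 60 °C
Reagents that add atoms: bis(pinacolato)diboron, CC1(C)OB(OC1(C)C)B1OC(C)(C)C(C)(C)O1 (its boryl group is present in 5 only and is lost again on the way to 6)
Why: Sterically controlled Ir-catalysed C–H borylation reaches only C5–H, the one position without an ortho substituent and meta to both oxygens, and a one-pot acylative Suzuki–Miyaura coupling with the anhydride converts C–B into C–acetyl.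

**Step 4**
Reactants: 6 1-[3,5-bis(methoxymethoxy)phenyl]ethanone
Product: 7 1-[2,6-dibromo-3,5-bis(methoxymethoxy)phenyl]ethanone
Conditions: NBS (2.1 equiv), MeCN, 0 °C → rt, dark
Reagents that add atoms: N-bromosuccinimide, O=C1CCC(=O)N1Br
Why: In this double electrophilic aromatic bromination each bromine enters para to one ether and ortho to the other, as is usual for 3,5-dialkoxyaryl carbonyl compounds; C4 between the two acetals stays free and the activated ring reacts faster than the ketone α-position.

**Step 5**
Reactants: 7 1-[2,6-dibromo-3,5-bis(methoxymethoxy)phenyl]ethanone; 8 prenyl bromide (1-bromo-3-methylbut-2-ene)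
Product: 12 1-[3,5-bis(methoxymethoxy)-2,6-bis(3-methylbut-2-enyl)phenyl]ethanone, via the dibromo lithium enolate 9 (not isolated), via the 2,6-dilithiated lithium enolate 10 (not isolated), via the diprenyl lithium enolate 11 (not isolated)
Conditions: LiHMDS (1.05 equiv), THF, −78 °C; t-BuLi (5.2 equiv, the first equivalent re-lithiates the liberated HN(SiMe3)2), −78 °C; CuBr·SMe2 (0.2 equiv), 8 (2.5 equiv), −78 → −40 °C; AcOH quench
Reagents that add atoms: lithium hexamethyldisilazide, [Li]N([Si](C)(C)C)[Si](C)(C)C, and tert-butyllithium, [Li]C(C)(C)C (lithium is present in 9–11 only, none in 12)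
Why: The ketone is masked in situ as its enolate, double bromine–lithium exchange gives MOM-chelated aryllithiums, and copper-assisted SN2 allylation with prenyl bromide occurs at temperatures where the hindered enolate is not alkylated.

**Step 6 (key step)**
Reactants: 12 1-[3,5-bis(methoxymethoxy)-2,6-bis(3-methylbut-2-enyl)phenyl]ethanone; 3 1-iodo-2,4-bis(methoxymethoxy)benzene
Product: 16 2-[3,5-dihydroxy-2,6-bis(3-methylbut-2-enyl)phenyl]-1-benzofuran-6-ol, via the potassium enolate 13 (not isolated), via the tetra-MOM deoxybenzoin 14 (not isolated), via the tetrahydroxy deoxybenzoin 15 (not isolated)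
Conditions: t-BuOK (2.3 equiv), 3 (1.1 equiv), NH3(l)/THF 9:1, hν (350 nm, Pyrex), −33 °C; evaporate NH3; 1 M HCl, MeOH, 45 °C
Reagents that add atoms: potassium tert-butoxide, CC(C)(C)[O-].[K+] (potassium is present in 13 only)
Why: In this photostimulated SRN1 radical chain, electron transfer to 3 expels iodide and leaves the 2,4-bis(MOM-oxy)phenyl σ-radical, which is captured at the unhindered CH2 terminus of the twisted, aliphatic-like enolate 13 near the diffusion limit (faster than addition to, or H-abstraction from, the trisubstituted prenyl groups), the product radical anion passes its electron to the next molecule of 3, and acid then removes all four MOM groups so that the freed ortho-OH of 15 cyclodehydrates onto the ketone to give the aromatic furan; no stereocentre is formed.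

**Step 7**
Reactants: 16 2-[3,5-dihydroxy-2,6-bis(3-methylbut-2-enyl)phenyl]-1-benzofuran-6-ol
Product: 18 cathafuran C, via the o-quinone methide 17 (not isolated)
Conditions: DDQ (1.0 equiv, slow addition), toluene, 60 °C; recovered 16 is recycled
Reagents that add atoms: none
Why: In this DDQ cyclodehydrogenation of an o-prenylphenol, hydride abstraction from the benzylic CH2 (ortho to one OH, para to the other) gives o-quinone methide 17, which closes by oxa-6π electrocyclisation; the two prenyl/OH pairs of 16 are symmetry-equivalent so either one gives 18, and one equivalent of oxidant limits bis-chromene formation.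

## Compound list
1 | resorcinol | Oc1cccc(O)c1 | starting material
2 | 1,3-bis(methoxymethoxy)benzene | COCOc1cccc(OCOC)c1 | intermediate
3 | 1-iodo-2,4-bis(methoxymethoxy)benzene | COCOc1ccc(I)c(OCOC)c1 | intermediate
4 | acetic anhydride | CC(=O)OC(C)=O | starting material
5 | 2-[3,5-bis(methoxymethoxy)phenyl]-4,4,5,5-tetramethyl-1,3,2-dioxaborolane | COCOc1cc(OCOC)cc(c1)B1OC(C)(C)C(C)(C)O1 | intermediate
6 | 1-[3,5-bis(methoxymethoxy)phenyl]ethanone | CC(=O)c1cc(OCOC)cc(OCOC)c1 | intermediate
7 | 1-[2,6-dibromo-3,5-bis(methoxymethoxy)phenyl]ethanone | CC(=O)c1c(Br)c(OCOC)cc(OCOC)c1Br | intermediate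
8 | prenyl bromide (1-bromo-3-methylbut-2-ene) | CC(C)=CCBr | starting material
9 | lithium enolate of 7 | [Li]OC(=C)c1c(Br)c(OCOC)cc(OCOC)c1Br | intermediate
10 | 2,6-dilithiated lithium enolate | [Li]OC(=C)c1c([Li])c(OCOC)cc(OCOC)c1[Li] | intermediate
11 | lithium enolate of 12 | [Li]OC(=C)c1c(CC=C(C)C)c(OCOC)cc(OCOC)c1CC=C(C)C | intermediate
12 | 1-[3,5-bis(methoxymethoxy)-2,6-bis(3-methylbut-2-enyl)phenyl]ethanone | CC(=O)c1c(CC=C(C)C)c(OCOC)cc(OCOC)c1CC=C(C)C | intermediate
13 | potassium enolate of 12 | [K+].[O-]C(=C)c1c(CC=C(C)C)c(OCOC)cc(OCOC)c1CC=C(C)C | intermediate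
14 | 1-[3,5-bis(methoxymethoxy)-2,6-bis(3-methylbut-2-enyl)phenyl]-2-[2,4-bis(methoxymethoxy)phenyl]ethanone | COCOc1ccc(CC(=O)c2c(CC=C(C)C)c(OCOC)cc(OCOC)c2CC=C(C)C)c(OCOC)c1 | intermediate
15 | 2-(2,4-dihydroxyphenyl)-1-[3,5-dihydroxy-2,6-bis(3-methylbut-2-enyl)phenyl]ethanone | CC(C)=CCc1c(O)cc(O)c(CC=C(C)C)c1C(=O)Cc1ccc(O)cc1O | intermediate
16 | 2-[3,5-dihydroxy-2,6-bis(3-methylbut-2-enyl)phenyl]-1-benzofuran-6-ol | CC(C)=CCc1c(O)cc(O)c(CC=C(C)C)c1-c1cc2ccc(O)cc2o1 | intermediate
17 | o-quinone methide from 16 (3-hydroxy-5-(6-hydroxybenzofuran-2-yl)-6-(3-methylbut-2-enylidene)-4-(3-methylbut-2-enyl)cyclohexa-2,4-dienone) | CC(C)=CCC1=C(c2cc3ccc(O)cc3o2)C(=CC=C(C)C)C(=O)C=C1O | intermediate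
18 | cathafuran C (5-(6-hydroxy-1-benzofuran-2-yl)-2,2-dimethyl-6-(3-methylbut-2-enyl)-2H-chromen-7-ol; achiral) | CC(C)=CCc1c(O)cc2c(c1-c1cc3ccc(O)cc3o1)C=CC(C)(C)O2 | target

## Step count
- Total steps: 7.
- Longest linear sequence: 6 (steps 1 → 3 → 4 → 5 → 6 → 7). Step 2 is the side branch.

## Steps most likely to fail, with fallbacks

**Step 5.** The risks are incomplete double exchange on a species that is already anionic, protonation of the aryllithiums, and C-prenylation of the enolate. The fallback sets out from 7 and masks the carbonyl by a change of oxidation state instead of as an enolate. NaBH4 reduces 7 to racemic 1-[2,6-dibromo-3,5-bis(methoxymethoxy)phenyl]ethanol F1. Its lithium alkoxide is inert to t-BuLi, so bromine–lithium exchange and allylation with 8 give 1-[3,5-bis(methoxymethoxy)-2,6-bis(3-methylbut-2-enyl)phenyl]ethanol F2. Dess–Martin oxidation of F2 returns to the route at 12.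

**Step 6.** The risks are a chain that does not start or dies, reduction of the aryl radical back to 2, and acid-induced chroman formation during deprotection. The fallback sets out from 12 and replaces the anionic chain by a neutral radical addition. TBSOTf/Et3N converts 12 into its tert-butyldimethylsilyl enol ether F3. The same aryl radical is generated from 3 by a strongly reducing organic photocatalyst (10-phenylphenothiazine, 390 nm, NaHCO3, MeCN) and adds to the terminal CH2 of F3. Oxidation of the α-silyloxy radical and loss of silicon give 14, where the route is rejoined for the acid stage.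

**Step 7.** The risks are over-oxidation to the bis-chromene and attack of DDQ on the electron-rich triol. The fallback sets out from 16 and uses alkene activation instead of hydride abstraction. PhSeCl (1 equiv, CH2Cl2, −78 °C) triggers a Markovnikov 6-endo selenoetherification to racemic 5-(6-hydroxy-1-benzofuran-2-yl)-2,2-dimethyl-6-(3-methylbut-2-enyl)-3-(phenylselanyl)chroman-7-ol F4. H2O2 then forms the selenoxide, which can only eliminate toward C4 because C2 is quaternary, giving 18 directly.

## Further compounds
F1 | step 5 | 1-[2,6-dibromo-3,5-bis(methoxymethoxy)phenyl]ethanol (racemic) | CC(O)c1c(Br)c(OCOC)cc(OCOC)c1Br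
F2 | step 5 | 1-[3,5-bis(methoxymethoxy)-2,6-bis(3-methylbut-2-enyl)phenyl]ethanol (racemic) | CC(O)c1c(CC=C(C)C)c(OCOC)cc(OCOC)c1CC=C(C)C
F3 | step 6 | tert-butyldimethylsilyl enol ether of 12 | CC(C)(C)[Si](C)(C)OC(=C)c1c(CC=C(C)C)c(OCOC)cc(OCOC)c1CC=C(C)C
F4 | step 7 | 5-(6-hydroxy-1-benzofuran-2-yl)-2,2-dimethyl-6-(3-methylbut-2-enyl)-3-(phenylselanyl)chroman-7-ol (racemic) | CC(C)=CCc1c(O)cc2OC(C)(C)C([Se]c3ccccc3)Cc2c1-c1cc2ccc(O)cc2o1
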